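**Plan**

1. Cuts: the C2'–C3' single bond of the diene (Suzuki–Miyaura union of a chroman alkenylboronate with an alkenyl iodide); in the carbocycle, the bond between the side-chain-bearing alkene carbon C1 and the quaternary C6; in the chroman, the O1–C8a aryl ether bond and the C4–C4a bond.
2. Enabling feature: C6 of the cyclohexene carries two identical methyls and no hydrogen, and C1 is an sp2 carbon of the tetrasubstituted C1=C2 alkene. A C1 alkenylpalladium can therefore add 6-exo to an isopropenyl group; the neopentyl palladium left on the former =CH2 has no β-hydrogen and is reduced to the second methyl, so ring, quaternary carbon and regiodefined tetrasubstituted alkene arise in one event.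
3. Carbocycle, forward: directed syn-carbomagnesiation/iodination gives the acyclic (Z)-iodo-diene, the reductive Heck reaction closes the ring, then iodide, acetylide and zirconium-catalysed methylalumination/iodination give the (E)-2-methylalkenyl iodide.
4. Chroman, forward: (S)-2-methylglycidol is tritylated, homologated to the vinyl carbinol and joined to the fluoroarene by B-alkyl Suzuki coupling; SNAr closes the pyran ring; the CH2OH arm becomes CHO, then the (E)-alkenylboronate.
5. The two halves are coupled to the (E,E)-diene and the methyl ester is saponified.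
6. Stereochemistry: the single stereocentre (chroman C2, R) is bought with (S)-2-methylglycidol and none of its bonds is broken afterwards; alkene geometries come from syn-carbometalations, Takai–Utimoto olefination and stereoretentive couplings.

Key step: step 2

Assumption: C2 of the chroman is read from the SMILES as R; (S)-2-methylglycidol has the same spatial arrangement at that carbon (the letter changes only through the priority rules), and 1, 2, 11 and 15 are taken as commercial.

**Route**

Step 1
Reactants: 1 5-bromo-2-methylpent-1-ene; 2 pent-3-yn-1-ol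
Product: 5 (Z)-3-iodo-4,8-dimethylnona-3,8-dien-1-ol, via Grignard reagent 3 (not isolated), via alkenylmagnesium alkoxide 4 (not isolated)
Conditions: Mg, THF, rt (1 to 3, 3.5 equiv); then 2, Fe(acac)3 (15 mol %), THF, −20 to 0 °C; then I2, −78 to 0 °C; aq NH4Cl
Reagents that add atoms: iodine, II
Why: Alkoxide-directed, Fe-catalysed syn-carbomagnesiation of a homopropargylic alcohol: the first equivalent of 3 forms the magnesium alkoxide of 2, the alkyl group then adds to the alkyne carbon remote from oxygen and magnesium to the near carbon on the same face (five-membered chelate), and iodinolysis with retention should place iodine cis to the 4-methylpent-4-enyl chain, the geometry the ring closure needs.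

Step 2
Reactants: 5 (Z)-3-iodo-4,8-dimethylnona-3,8-dien-1-ol
Product: 6 2-(2,6,6-trimethylcyclohex-1-en-1-yl)ethan-1-ol
Conditions: Pd(OAc)2 (10 mol %), PPh3 (25 mol %), HCO2Na (2 equiv), Et4NCl (1 equiv), DMF, degassed, 80 °C
Reagents that add atoms: none
Why: Zerovalent palladium inserts into the C–I bond of 5 with retention, the alkenylpalladium adds across the 1,1-disubstituted alkene with the alkenyl carbon bonding to the internal alkene carbon, and the resulting neopentyl-type alkylpalladium, which has no β-hydrogen, exchanges iodide for formate, loses CO2 and reductively eliminates C–H, so the former =CH2 becomes the second methyl of the quaternary carbon. The closest known reaction type is the intramolecular reductive Heck cyclisation (Heck insertion with hydride capture) used to build quaternary carbons. The cyclohexene closes in the 6-exo-trig mode. No stereocentre is formed because the new quaternary carbon carries two methyls; the only geometric demand, palladium cis to the tether, is met by the Z geometry fixed in step 1. The step needs 6-exo over 7-endo insertion, secured by the three-carbon tether and the preference of palladium for the terminal CH2, and insertion faster than formate reduction of the alkenylpalladium, secured by intramolecularity. The tetrasubstituted ring alkene is the untouched alkene of the alkenyl iodide, so no positional isomer of the ring double bond can form.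

Step 3
Reactants: 6 2-(2,6,6-trimethylcyclohex-1-en-1-yl)ethan-1-ol
Product: 7 2-(2-iodoethyl)-1,3,3-trimethylcyclohex-1-ene
Conditions: PPh3, I2, imidazole, CH2Cl2, 0 °C to rt
Reagents that add atoms: iodine, II
Why: Appel-type iodination, in which the primary alcohol is activated as an alkoxyphosphonium ion and displaced by iodide in an SN2 reaction that should leave the hindered tetrasubstituted alkene untouched.

Step 4
Reactants: 7 2-(2-iodoethyl)-1,3,3-trimethylcyclohex-1-ene
Product: 8 2-(but-3-yn-1-yl)-1,3,3-trimethylcyclohex-1-ene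
Conditions: LiC≡CH·H2NCH2CH2NH2 (2 equiv), DMSO, 15 °C to rt
Reagents that add atoms: lithium acetylide ethylenediamine complex, [Li]C#C.NCCN
Why: SN2 alkylation of lithium acetylide by an unhindered primary iodide in DMSO, a standard entry to terminal alkynes from homoallylic iodides.

Step 5
Reactants: 8 2-(but-3-yn-1-yl)-1,3,3-trimethylcyclohex-1-ene
Product: 10 2-[(3E)-4-iodo-3-methylbut-3-en-1-yl]-1,3,3-trimethylcyclohex-1-ene, via alkenylalane 9 (not isolated)
Conditions: Me3Al (2.5 equiv), Cp2ZrCl2 (0.3 equiv), CH2Cl2, rt; then I2, THF, −30 to 0 °C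
Reagents that add atoms: trimethylaluminium, C[Al](C)C; iodine, II
Why: Negishi zirconium-catalysed carboalumination adds methyl and aluminium syn across the terminal alkyne with aluminium on the terminal carbon, and iodinolysis with retention should give the (E)-2-methylalkenyl iodide while the tetrasubstituted ring alkene stays inert.

Step 6
Reactants: 11 (S)-2-methylglycidol
Product: 12 (R)-2-methyl-2-[(triphenylmethoxy)methyl]oxirane
Conditions: Ph3CCl, Et3N, DMAP (cat.), CH2Cl2, 0 °C to rt
Reagents that add atoms: trityl chloride, ClC(c1ccccc1)(c1ccccc1)c1ccccc1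
Why: Tritylation of the primary alcohol under amine base avoids the alkoxide and hence the Payne rearrangement; the spatial arrangement is unchanged and the descriptor changes from S to R only through the priority rules.

Step 7
Reactants: 12 (R)-2-methyl-2-[(triphenylmethoxy)methyl]oxirane
Product: 13 (R)-2-methyl-1-(triphenylmethoxy)but-3-en-2-ol
Conditions: Me3S+ I− (3 equiv), n-BuLi (2.9 equiv), THF, −10 °C to rt
Reagents that add atoms: trimethylsulfonium iodide, C[S+](C)C.[I-]
Why: One-carbon homologation of a terminal epoxide to an allylic alcohol: dimethylsulfonium methylide opens the epoxide at the CH2 carbon and the sulfonium betaine loses Me2S by ylide-mediated elimination, so the C–O bond at the stereocentre is never broken and the configuration is retained.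

Step 8
Reactants: 13 (R)-2-methyl-1-(triphenylmethoxy)but-3-en-2-ol; 15 methyl 3-bromo-4-fluorobenzoate
Product: 16 methyl 4-fluoro-3-[(3R)-3-hydroxy-3-methyl-4-(triphenylmethoxy)butyl]benzoate, via alkylborane 14 (not isolated)
Conditions: 9-BBN (2.2 equiv), THF, 0 °C to rt; then 15, Pd(dppf)Cl2 (5 mol %), aq K3PO4, DMF, 60 °C
Reagents that add atoms: none
Why: Anti-Markovnikov hydroboration of the vinyl group with 9-BBN followed by B-alkyl Suzuki–Miyaura coupling at the aryl bromide; aryl fluoride and ester are inert and the stereocentre is not involved.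

Step 9
Reactants: 16 methyl 4-fluoro-3-[(3R)-3-hydroxy-3-methyl-4-(triphenylmethoxy)butyl]benzoate
Product: 17 methyl (2R)-2-methyl-2-[(triphenylmethoxy)methyl]-3,4-dihydro-2H-chromene-6-carboxylate
Conditions: KN(SiMe3)2 (1.1 equiv), THF/DMF, 0 to 50 °C
Reagents that add atoms: none
Why: Intramolecular nucleophilic aromatic substitution, in which the tertiary potassium alkoxide displaces the fluoride activated by the para ester through a Meisenheimer adduct; the C–O bond of the stereocentre is kept, so C2 of the chroman is formed with retention as R.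

Step 10
Reactants: 17 methyl (2R)-2-methyl-2-[(triphenylmethoxy)methyl]-3,4-dihydro-2H-chromene-6-carboxylate
Product: 18 methyl (2R)-2-(hydroxymethyl)-2-methyl-3,4-dihydro-2H-chromene-6-carboxylate
Conditions: TsOH·H2O (10 mol %), MeOH/CH2Cl2, rt
Reagents that add atoms: none
Why: Acid-catalysed solvolysis of the trityl ether via the trityl cation, which is captured by methanol; the alkyl aryl ether and the ester should survive.

Step 11
Reactants: 18 methyl (2R)-2-(hydroxymethyl)-2-methyl-3,4-dihydro-2H-chromene-6-carboxylate
Product: 19 methyl (2R)-2-formyl-2-methyl-3,4-dihydro-2H-chromene-6-carboxylate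
Conditions: Dess–Martin periodinane, NaHCO3, CH2Cl2, rt
Reagents that add atoms: none
Why: Dess–Martin oxidation of the primary alcohol to an aldehyde that has no α-hydrogen and therefore cannot enolise or epimerise.

Step 12
Reactants: 19 methyl (2R)-2-formyl-2-methyl-3,4-dihydro-2H-chromene-6-carboxylate
Product: 20 methyl (2R)-2-methyl-2-[(E)-2-(4,4,5,5-tetramethyl-1,3,2-dioxaborolan-2-yl)ethenyl]-3,4-dihydro-2H-chromene-6-carboxylate
Conditions: Cl2CHBpin (2 equiv), CrCl2 (8 equiv), LiI (4 equiv), THF, rt
Reagents that add atoms: 2-(dichloromethyl)-4,4,5,5-tetramethyl-1,3,2-dioxaborolane, ClC(Cl)B1OC(C)(C)C(C)(C)O1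
Why: Takai–Utimoto olefination, in which the geminal dichromium species from the dihalomethylboronate adds to the aldehyde and eliminates to the (E)-alkenylboronate, a selectivity that holds for α-quaternary aldehydes.

Step 13
Reactants: 10 2-[(3E)-4-iodo-3-methylbut-3-en-1-yl]-1,3,3-trimethylcyclohex-1-ene; 20 methyl (2R)-2-methyl-2-[(E)-2-(4,4,5,5-tetramethyl-1,3,2-dioxaborolan-2-yl)ethenyl]-3,4-dihydro-2H-chromene-6-carboxylate
Product: 21 methyl (2R)-2-methyl-2-[(1E,3E)-4-methyl-6-(2,6,6-trimethylcyclohex-1-en-1-yl)hexa-1,3-dien-1-yl]-3,4-dihydro-2H-chromene-6-carboxylate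
Conditions: Pd(PPh3)4 (5 mol %), aq K3PO4 (3 equiv), THF, degassed, 45 °C
Reagents that add atoms: none
Why: Suzuki–Miyaura coupling of an alkenyl iodide with an alkenylboronate proceeds with retention at both alkenes and should give the (E,E)-diene under basic conditions that do not ionise the tertiary allylic aryl ether.

Step 14
Reactants: 21 methyl (2R)-2-methyl-2-[(1E,3E)-4-methyl-6-(2,6,6-trimethylcyclohex-1-en-1-yl)hexa-1,3-dien-1-yl]-3,4-dihydro-2H-chromene-6-carboxylate
Product: 22 (2R)-2-methyl-2-[(1E,3E)-4-methyl-6-(2,6,6-trimethylcyclohex-1-en-1-yl)hexa-1,3-dien-1-yl]-3,4-dihydro-2H-chromene-6-carboxylic acid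
Conditions: LiOH·H2O (5 equiv), THF/MeOH/H2O, 40 °C; then AcOH to pH 5, 0 °C
Reagents that add atoms: lithium hydroxide, [Li+].[OH-]
Why: Saponification of the methyl ester by acyl substitution with hydroxide, followed by acidification with acetic acid only, which should keep the acid-labile dienylic tertiary aryl ether and hence the stereocentre intact.

**Compound list**

1 | 5-bromo-2-methylpent-1-ene | C=C(C)CCCBr | starting material
2 | pent-3-yn-1-ol | CC#CCCO | starting material
3 | (4-methylpent-4-en-1-yl)magnesium bromide (formed in situ) | C=C(C)CCC[Mg]Br | intermediate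
4 | bromomagnesium (Z)-3-(bromomagnesio)-4,8-dimethylnona-3,8-dien-1-olate (formed in situ) | C=C(C)CCC/C(C)=C(/CCO[Mg]Br)[Mg]Br | intermediate
5 | (Z)-3-iodo-4,8-dimethylnona-3,8-dien-1-ol | C=C(C)CCC/C(C)=C(/CCO)I | intermediate
6 | 2-(2,6,6-trimethylcyclohex-1-en-1-yl)ethan-1-ol | CC1=C(CCO)C(C)(C)CCC1 | intermediate
7 | 2-(2-iodoethyl)-1,3,3-trimethylcyclohex-1-ene | CC1=C(CCI)C(C)(C)CCC1 | intermediate
8 | 2-(but-3-yn-1-yl)-1,3,3-trimethylcyclohex-1-ene | CC1=C(CCC#C)C(C)(C)CCC1 | intermediate
9 | dimethyl[(1E)-2-methyl-4-(2,6,6-trimethylcyclohex-1-en-1-yl)but-1-en-1-yl]alane (formed in situ) | CC1=C(CC/C(C)=C/[Al](C)C)C(C)(C)CCC1 | intermediate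
10 | 2-[(3E)-4-iodo-3-methylbut-3-en-1-yl]-1,3,3-trimethylcyclohex-1-ene | CC1=C(CC/C(C)=C/I)C(C)(C)CCC1 | intermediate
11 | (S)-2-methylglycidol, [(2S)-2-methyloxiran-2-yl]methanol | OC[C@@]1(C)CO1 | starting material
12 | (R)-2-methyl-2-[(triphenylmethoxy)methyl]oxirane | O(C[C@@]1(C)CO1)C(c1ccccc1)(c1ccccc1)c1ccccc1 | intermediate
13 | (R)-2-methyl-1-(triphenylmethoxy)but-3-en-2-ol | O(C[C@@](O)(C)C=C)C(c1ccccc1)(c1ccccc1)c1ccccc1 | intermediate
14 | 9-[(3R)-3-hydroxy-3-methyl-4-(triphenylmethoxy)butyl]-9-borabicyclo[3.3.1]nonane (formed in situ) | O(C[C@@](O)(C)CCB1C2CCCC1CCC2)C(c1ccccc1)(c1ccccc1)c1ccccc1 | intermediate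
15 | methyl 3-bromo-4-fluorobenzoate | COC(=O)c1ccc(F)c(Br)c1 | starting material
16 | methyl 4-fluoro-3-[(3R)-3-hydroxy-3-methyl-4-(triphenylmethoxy)butyl]benzoate | O(C[C@@](O)(C)CCc1cc(C(=O)OC)ccc1F)C(c1ccccc1)(c1ccccc1)c1ccccc1 | intermediate
17 | methyl (2R)-2-methyl-2-[(triphenylmethoxy)methyl]-3,4-dihydro-2H-chromene-6-carboxylate | O(C[C@@]1(C)CCc2cc(C(=O)OC)ccc2O1)C(c1ccccc1)(c1ccccc1)c1ccccc1 | intermediate
18 | methyl (2R)-2-(hydroxymethyl)-2-methyl-3,4-dihydro-2H-chromene-6-carboxylate | OC[C@@]1(C)CCc2cc(C(=O)OC)ccc2O1 | intermediate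
19 | methyl (2R)-2-formyl-2-methyl-3,4-dihydro-2H-chromene-6-carboxylate | O=C[C@@]1(C)CCc2cc(C(=O)OC)ccc2O1 | intermediate
20 | methyl (2R)-2-methyl-2-[(E)-2-(4,4,5,5-tetramethyl-1,3,2-dioxaborolan-2-yl)ethenyl]-3,4-dihydro-2H-chromene-6-carboxylate | CC1(C)OB(/C=C/[C@@]2(C)CCc3cc(C(=O)OC)ccc3O2)OC1(C)C | intermediate
21 | methyl (2R)-2-methyl-2-[(1E,3E)-4-methyl-6-(2,6,6-trimethylcyclohex-1-en-1-yl)hexa-1,3-dien-1-yl]-3,4-dihydro-2H-chromene-6-carboxylate | CC1=C(CC/C(C)=C/C=C/[C@@]2(C)CCc3cc(C(=O)OC)ccc3O2)C(C)(C)CCC1 | intermediate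
22 | (2R)-2-methyl-2-[(1E,3E)-4-methyl-6-(2,6,6-trimethylcyclohex-1-en-1-yl)hexa-1,3-dien-1-yl]-3,4-dihydro-2H-chromene-6-carboxylic acid | CC1=C(CC/C(C)=C/C=C/[C@@]2(C)CCc3cc(C(=O)O)ccc3O2)C(C)(C)CCC1 | target

**Count and risks**

Total step count: 14. Longest linear sequence: 9 steps (steps 6 to 12, then 13 and 14); the carbocyclic branch has 5 steps before the union.

Step 1 is the most likely to fail. β-Hydride loss from the alkyl–iron species can outrun carbometalation and give hydrometalation or reduction of the alkyne, and regio- or stereocontrol of the addition may erode with a primary alkyl Grignard reagent. The fallback sets out from Grignard reagent 3 and comes back at alkyne 8, using a copper-mediated conjugate carbometalation instead of the directed iron-catalysed one. 3 is transmetallated with CuBr·SMe2 (THF, −40 °C) to (4-methylpent-4-en-1-yl)copper F1, which adds syn across commercial ethyl but-2-ynoate F2 at −78 °C to give the α-cuprio enoate F3. Iodine at −78 °C gives ethyl (Z)-2-iodo-3,7-dimethylocta-2,7-dienoate F4 with iodine cis to the chain. i-Bu2AlH reduces F4 to (Z)-2-iodo-3,7-dimethylocta-2,7-dien-1-ol F5, and the same formate-terminated 6-exo Heck closure gives (2,6,6-trimethylcyclohex-1-en-1-yl)methanol F6. PBr3 converts F6 into 2-(bromomethyl)-1,3,3-trimethylcyclohex-1-ene F7, LiCH2C≡CSiMe3 displaces the bromide to give the silylalkyne F8, and K2CO3/MeOH removes silicon to give 8.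

Step 2 is second. Formate can reduce the alkenylpalladium before the congested insertion takes place, and the neopentylpalladium can be captured by the neighbouring ring alkene (3-exo) and rearrange instead of being reduced. The fallback gives up the organopalladium closure and forms the same ring bond by cation–olefin cyclisation. It branches from no numbered compound: it replaces compounds 1 to 7, sets out from commercial pseudoionone F9 and comes back to the route at alkyne 8. Cold concentrated H2SO4 cyclises F9 to β-ionone F10 (6-endo attack of the trisubstituted alkene on the tertiary cation, the conjugated tetrasubstituted alkene being the thermodynamic product). Conjugate reduction with [(Ph3P)CuH]6 gives dihydro-β-ionone F11. LiN(i-Pr)2 and ClP(O)(OEt)2 at −78 °C give the kinetic enol phosphate F12, and a further 2.2 equiv of LiN(i-Pr)2 eliminates it to 8.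

Step 9 is third. Displacement of a fluoride that is activated only by a para ester by a hindered tertiary alkoxide may be slow, so that attack on the ester or decomposition of the alkoxide takes over. The fallback sets out from alkylborane 14 and comes back at 17, replacing SNAr by palladium-catalysed C–O bond formation. 14 is coupled at the C–I bond of commercial methyl 4-bromo-3-iodobenzoate F13 (Pd(dppf)Cl2, aq K3PO4, rt) to give methyl 4-bromo-3-[(3R)-3-hydroxy-3-methyl-4-(triphenylmethoxy)butyl]benzoate F14. F14 is then closed to 17 by intramolecular etherification (Pd(OAc)2, 2-(di-tert-butylphosphino)-1,1'-binaphthyl, Cs2CO3, toluene, 80 °C), which leaves the stereocentre untouched.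

Further compounds
F1 | step 1 | (4-methylpent-4-en-1-yl)copper | C=C(C)CCC[Cu]
F2 | step 1 | ethyl but-2-ynoate (commercial starting material of the fallback) | CCOC(=O)C#CC
F3 | step 1 | ethyl (Z)-2-cuprio-3,7-dimethylocta-2,7-dienoate | CCOC(=O)/C([Cu])=C(C)/CCCC(C)=C
F4 | step 1 | ethyl (Z)-2-iodo-3,7-dimethylocta-2,7-dienoate | CCOC(=O)/C(I)=C(C)/CCCC(C)=C
F5 | step 1 | (Z)-2-iodo-3,7-dimethylocta-2,7-dien-1-ol | OC/C(I)=C(C)/CCCC(C)=C
F6 | step 1 | (2,6,6-trimethylcyclohex-1-en-1-yl)methanol | OCC1=C(C)CCCC1(C)C
F7 | step 1 | 2-(bromomethyl)-1,3,3-trimethylcyclohex-1-ene | BrCC1=C(C)CCCC1(C)C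
F8 | step 1 | trimethyl[4-(2,6,6-trimethylcyclohex-1-en-1-yl)but-1-yn-1-yl]silane | C[Si](C)(C)C#CCCC1=C(C)CCCC1(C)C
F9 | step 2 | pseudoionone, (3E,5E)-6,10-dimethylundeca-3,5,9-trien-2-one (commercial starting material of the fallback) | CC(=O)/C=C/C=C(\C)CCC=C(C)C
F10 | step 2 | β-ionone, (E)-4-(2,6,6-trimethylcyclohex-1-en-1-yl)but-3-en-2-one | CC(=O)/C=C/C1=C(C)CCCC1(C)C
F11 | step 2 | dihydro-β-ionone, 4-(2,6,6-trimethylcyclohex-1-en-1-yl)butan-2-one | CC(=O)CCC1=C(C)CCCC1(C)C
F12 | step 2 | diethyl 4-(2,6,6-trimethylcyclohex-1-en-1-yl)but-1-en-2-yl phosphate | C=C(CCC1=C(C)CCCC1(C)C)OP(=O)(OCC)OCC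
F13 | step 9 | methyl 4-bromo-3-iodobenzoate (commercial starting material of the fallback) | COC(=O)c1ccc(Br)c(I)c1
F14 | step 9 | methyl 4-bromo-3-[(3R)-3-hydroxy-3-methyl-4-(triphenylmethoxy)butyl]benzoate | O(C[C@@](O)(C)CCc1cc(C(=O)OC)ccc1Br)C(c1ccccc1)(c1ccccc1)c1ccccc1
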